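## The problem

The target is an abietane in which ring C is a fully substituted acylhydroquinone (hydroxyls on C11 and C14, methoxy on C12, isopropyl on C13). Ring B carries the C7 aryl ketone, rings A and B are trans-fused, and a δ-lactone C19(=O)–O–C20 bridges C4 and C10 across ring A. There are three contiguous stereocentres (C4, C5, C10), two of them quaternary. Because the lactone can only span the 1,3-diaxial positions of ring A, C4 follows from C10 once ring A and the lactone both exist, so the real tasks are the absolute configuration of the all-carbon quaternary C10 and the anti relation of H5 to C20. C10 bears four different carbon substituents and no heteroatom, so it must come from an enantioselective C–C bond formation or from telling apart two like groups on a prochiral carbon. Ring C needs four different substituents in a fixed order with only one of its three oxygens methylated, so the methoxy group should arrive in place and the air-sensitive hydroquinone should be uncovered last. C5 lies β to the C7 carbonyl, so while C4 carries an anion-stabilising group a retro-Michael pathway threatens what has been set. The enabling feature is that C10 carries the OCH2 carbon C20, which is esterified to C19: the C19–C4 unit can be hung from C20 on an achiral 4,4-disubstituted cyclohexadienone that is ring B (C7 carbonyl, C5 and C9 as enantiotopic β-carbons), and delivery of C4 to C5 then creates the lactone, C5 and C10 in one event.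

## Retrosynthesis

**Ring C, 29 back to 26.** The last disconnection cuts C9–C11 and returns the C7 ketone and the C14 phenol to masked forms. Forward, cyclobutenone 26 opens to vinylketene 27, which closes onto C9 and tautomerises to the protected hydroquinone 28; aqueous acid then gives 29. Compared with stepwise oxidation of a preformed arene, the four ring C substituents arrive in one piece in an order fixed by the four-membered ring, with the C12 oxygen already methylated. Precursor 26 has no arene and no free phenol. The forward reaction must open the cyclobutenone with the silyloxy group turning outward so that the alkenyl arm meets the ketene carbon.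

**Cyclobutenone, 26 back to 23, then to 19 and 20.** The cuts are C13–isopropyl and C8–C14. Adding C8 to dimethyl squarate 20 first, then the isopropyl group to the remaining carbonyl, followed by a 1,3-carbonyl transposition through 24 and 25, puts isopropyl next to the carbinol carbon (C13 next to C14) and methoxy next to the new carbonyl (C12 next to C11). The reverse order would exchange them. C8 is the nucleophilic carbon because it is the α-carbon of the ring B enone and is reachable as alkenyllithium 21 from bromoalkene 19; a C9 anion would need a β-functionalised enone that the route does not provide. Compound 19 holds all three stereocentres but no ring C. The forward step must achieve halogen–metal exchange and carbonyl addition without touching the hindered lactone.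

**Ring A, 19 back to 17.** The cut is C3–C4. Enolate 18 can be alkylated only from the face that carries the C1–C3 arm, so the bridging geometry fixes C4 and both C4 epimers of 17 converge. Cutting C1–C10 instead is not possible, because C10 must already be quaternary in the key step. The precursor 17 is a bicyclic lactone with a simple iodopropyl chain. The forward step needs the C7 carbonyl masked so that base meets only the lactone α-hydrogen.

**Functional group changes, 17 back to 12.** No skeletal bond is cut. The iodide comes from alcohol 16, the C4–H from sulfone 15, and the ketal and C8 bromide from enone 12 by way of 14. Bromine goes in while the enone is still present, since only the enone allows α-halogenation. It precedes the ketal so that one ketalisation serves both the enolate alkylation and the organolithium chemistry. The sulfone leaves once C7 is masked, so that no reducible enone remains.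

**Key step, 12 back to 11.** The cut is C4–C5. It removes the lactone ring and both stereocentres at once and leads back to dienone 11, which is achiral apart from its labile sulfonyl carbon. Neighbouring cuts (C19–O, C20–O) would keep C10 stereogenic and solve nothing. The forward reaction must distinguish the two enone arms of 11.

**Dienone, 11 back to commercial materials.** Dienone 11 comes from diene ester 10 by oxidation of the doubly allylic CH2, and 10 from alcohol 9 and acid 4 by esterification. Alcohol 9 comes from acid 8, which is the Birch reductive alkylation product of benzoic acid 5 with bromide 6 through enediolate 7. Acid 4 comes from ester 3, made from bromo ester 1 and sulfinate 2. The Birch route delivers the quaternary carbon with its two arms in one step and reaches the dienone oxidation level without repeated dehydrogenation of a cyclohexanone.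

## Roads not taken

**Alternative 1: alkyne cyclotrimerisation.**
- The cut is C8–C9, C11–C12 and C13–C14, so that rings B and C form together. Forward, the two boryl alkynes of the lactone-bridged diyne A2 couple on a Cp*RuCl(cod) catalyst to a ruthenacycle, which inserts 3-methylbut-1-yne A3 and gives the bis-boronate A1.
- Merits: two rings and a hexasubstituted arene in one operation. The C–B bonds sit at C11 and C14 and oxidise to the phenols without a regiochemical question.
- Weak points: A2 already contains ring A, the lactone and all three stereocentres, so the step does nothing for the stereochemical problem. A3 brings C12 as C–H, so the methoxy group must be added later between two oxygens on an electron-rich ring. The insertion sense of A3 next to two boryl groups is not assured. The C7 silyl ether must be oxidised to the ketone next to a hydroquinone.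
- Comparison: this road is better in bonds formed per step and in convergence. The chosen plan offers a key step that itself creates C5 and C10, and a ring C that arrives from 20 with the methoxy group in place and the substituent order fixed.

**Alternative 2: methoxyquinone Diels–Alder.**
- The cut is C7–C8 and C9–C10. Forward, the ring A vinylcyclohexene A5 adds to the unsubstituted double bond of quinone A6, and enolisation aromatises ring C to give A4.
- Merits: the whole ring C oxidation pattern arrives intact, the step is convergent, and the reaction class is well known. For ring C it is shorter than the chosen plan, which needs three steps.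
- Weak points: C10 is made at a tetrasubstituted diene terminus, and the diene face is chosen only by the difference between methyl and ester on C4. The orientation of A6 depends on remote methoxy and isopropyl groups, so two regioisomers are likely. A4 still needs trans-selective saturation of C5=C6, C7 oxidation beside a free hydroquinone, and lactonisation. A5 must be obtained enantiopure with its own quaternary centre.
- Comparison: the chosen plan offers catalyst control of absolute configuration, a tether that fixes the C5/C10 relation, and a C7 oxygen present from the dienone stage.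

**Alternative 3: podocarpic acid relay with amidyl radical lactonisation.**
- The cut is O–C20. (+)-Podocarpic acid A8 is elaborated to the C19 primary amide A9. Its N-iodo derivative A10 (PhI(OAc)2, I2) is photolysed, a C20 hydrogen is transferred to the amidyl radical, and the C20 iodide is displaced by the amide oxygen; hydrolysis gives lactone A7.
- Merits: the chiral pool supplies rings A to C and all three stereocentres in the correct absolute sense. No stereocentre has to be built. To the carbon skeleton with the lactone this is the shortest road and in that respect better than the chosen plan.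
- Weak points: the hydrogen transfer to C20 passes through a seven-membered transition state and competes with the usual six-membered transfers from C2 and C6. A7 lacks both the C11 and C14 oxygens, which must be introduced on a ring deactivated by the C7 ketone without disturbing the C12 methyl ether. Only one enantiomeric series is available.
- Comparison: the chosen plan is independent of the natural source, gives either enantiomer by choice of catalyst, and has a ring C construction in which no aromatic C–H oxidation is needed.

Key step: step 7

Assumption: the quinine-derived thiourea named in step 7 is taken to select the enone arm that leads to (4aR,8aS)-12; should it favour the other arm, its pseudoenantiomer 1-[3,5-bis(trifluoromethyl)phenyl]-3-[(8R,9R)-6'-methoxycinchonan-9-yl]thiourea is used with no other change.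
Assumption: in step 14 the new carbonyl oxygen is taken to come from water during the bicarbonate work-up (hydrolysis of the methoxy-stabilised cation).

## Route

Step 1
Reactants: 1 methyl 2-bromopropanoate; 2 sodium benzenesulfinate
Product: 3 methyl 2-(phenylsulfonyl)propanoate (racemic)
Conditions: DMF, 25 °C
Reagents that add atoms: none
Why: SN2 S-alkylation of the sulfinate by the α-bromo ester gives the sulfone; the stereocentre is racemic and labile and is erased as an enolate in step 7.

Step 2
Reactants: 3 methyl 2-(phenylsulfonyl)propanoate
Product: 4 2-(phenylsulfonyl)propanoic acid (racemic)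
Conditions: LiOH·H2O, THF–H2O, 0 → 25 °C; then 1 M HCl, 0 °C
Reagents that add atoms: lithium hydroxide, [Li+].[OH-]
Why: Saponification of the methyl ester; the α-sulfonyl acid is stable at room temperature and is acidified cold to avoid decarboxylation.

Step 3
Reactants: 5 benzoic acid; 6 (3-bromopropoxy)(tert-butyl)dimethylsilane
Product: 8 1-[3-(tert-butyldimethylsilyloxy)propyl]cyclohexa-2,5-diene-1-carboxylic acid, via dilithium enediolate 7 (not isolated)
Conditions: Li, NH3(l), THF, −78 °C; 6, −78 → −33 °C; NH4Cl; aq. NaH2PO4 (pH 4)
Reagents that add atoms: none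
Why: Birch reductive alkylation: dissolving-metal reduction gives enediolate 7, which is alkylated at the ipso carbon by the primary bromide and so creates the future C10 with its C1–C3 arm; the product is achiral.

Step 4
Reactants: 8 1-[3-(tert-butyldimethylsilyloxy)propyl]cyclohexa-2,5-diene-1-carboxylic acid
Product: 9 {1-[3-(tert-butyldimethylsilyloxy)propyl]cyclohexa-2,5-dien-1-yl}methanol
Conditions: LiAlH4, THF, 0 → 65 °C; aq. NaOH work-up
Reagents that add atoms: none
Why: Hydride reduction of the carboxylic acid to the primary alcohol (future C20–OH); the skipped diene and the silyl ether are inert to LiAlH4.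

Step 5
Reactants: 9 {1-[3-(tert-butyldimethylsilyloxy)propyl]cyclohexa-2,5-dien-1-yl}methanol; 4 2-(phenylsulfonyl)propanoic acid
Product: 10 {1-[3-(tert-butyldimethylsilyloxy)propyl]cyclohexa-2,5-dien-1-yl}methyl 2-(phenylsulfonyl)propanoate
Conditions: DCC, DMAP (cat.), CH2Cl2, 0 → 25 °C
Reagents that add atoms: none
Why: Steglich esterification of the primary alcohol hangs the C19–C4 donor on C20 under conditions too mild to isomerise the diene.

Step 6
Reactants: 10 {1-[3-(tert-butyldimethylsilyloxy)propyl]cyclohexa-2,5-dien-1-yl}methyl 2-(phenylsulfonyl)propanoate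
Product: 11 {1-[3-(tert-butyldimethylsilyloxy)propyl]-4-oxocyclohexa-2,5-dien-1-yl}methyl 2-(phenylsulfonyl)propanoate
Conditions: (C5H5NH)2Cr2O7, t-BuOOH (decane), Celite, benzene, 10 → 25 °C
Reagents that add atoms: tert-butyl hydroperoxide, CC(C)(C)OO
Why: Allylic oxidation at the doubly allylic CH2 (the weakest C–H) by the tert-butylperoxy radical chain, for which the dichromate is the carrier and is not consumed in the balanced equation; the quaternary carbon blocks aromatisation, and the non-basic medium should keep 11 from cyclising before step 7.

Step 7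
Reactants: 11 {1-[3-(tert-butyldimethylsilyloxy)propyl]-4-oxocyclohexa-2,5-dien-1-yl}methyl 2-(phenylsulfonyl)propanoate
Product: 12 (4aR,8aS)-8a-[3-(tert-butyldimethylsilyloxy)propyl]-4-methyl-4-(phenylsulfonyl)-4,4a,5,8a-tetrahydro-1H-isochromene-3,6-dione (cis-fused; both C4 epimers)
Conditions: 1-[3,5-bis(trifluoromethyl)phenyl]-3-[(8S,9S)-6'-methoxycinchonan-9-yl]thiourea (10 mol%), toluene (0.05 M), −20 °C
Reagents that add atoms: none
Why: The quinuclidine nitrogen of the catalyst deprotonates the α-sulfonyl ester (both enantiomers of the donor give the same planar enolate) while the thiourea hydrogen-bonds to the dienone carbonyl, and the ion-paired enolate carbon C4 adds to C5 in an intramolecular Michael addition. The closest known reaction type is the amine-thiourea or phase-transfer desymmetrisation of 4,4-disubstituted cyclohexadienones by tethered malonates, β-keto esters and sulfonyl-stabilised carbanions. The δ-lactone closes in the 6-exo-trig mode, and the three-atom C20–O–C19 tether can reach only the dienone face that carries C20, so the fusion is cis and H5 ends up anti to C20. C10 and C5 are set together by the catalyst's choice between the enantiotopic β-carbons C5 and C9, since C10 becomes stereogenic only through that choice. C4 forms as a mixture, which does not matter because the sulfone is later exchanged for hydrogen and the centre is re-set in step 12. The step needs enantiotopic-group selectivity and a negligible uncatalysed background; the low carbon acidity of the donor in toluene without added base serves the second, and the remaining enone cannot react again because its β-carbon C9 is out of reach of the now quaternary C4. The low temperature limits reversal of the addition.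

Step 8
Reactants: 12 (4aR,8aS)-8a-[3-(tert-butyldimethylsilyloxy)propyl]-4-methyl-4-(phenylsulfonyl)-4,4a,5,8a-tetrahydro-1H-isochromene-3,6-dione
Product: 14 (4aR,8aR)-7-bromo-8a-[3-(tert-butyldimethylsilyloxy)propyl]-4-methyl-4-(phenylsulfonyl)-4,4a,5,8a-tetrahydro-1H-isochromene-3,6-dione (bromine on abietane C8), via dibromo ketone 13 (not isolated)
Conditions: Br2, CH2Cl2, 0 °C; then Et3N, 0 → 25 °C
Reagents that add atoms: bromine, BrBr
Why: Bromine addition across C8=C9 followed by E1cB loss of HBr (α-hydrogen from C8, bromide from C9) gives the α-bromo enone; the quaternary sulfonyl lactone has no acidic hydrogen, and C5 and C10 are not involved.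

Step 9
Reactants: 14 (4aR,8aR)-7-bromo-8a-[3-(tert-butyldimethylsilyloxy)propyl]-4-methyl-4-(phenylsulfonyl)-4,4a,5,8a-tetrahydro-1H-isochromene-3,6-dione
Product: 15 (4aR,8aR)-7-bromo-6,6-(ethylenedioxy)-8a-(3-hydroxypropyl)-4-methyl-4-(phenylsulfonyl)-1,4,4a,5,6,8a-hexahydro-3H-isochromen-3-one (C7 spiro-1,3-dioxolane in abietane numbering)
Conditions: HOCH2CH2OH (excess), TsOH·H2O (cat.), benzene, 80 °C, azeotropic water removal
Reagents that add atoms: ethylene glycol, OCCO
Why: Acid-catalysed ketalisation of the α-bromo enone, in which C8=C9 cannot migrate because C10 is quaternary; under the same acid the primary silyl ether is transferred to the excess diol, which frees the C3 hydroxyl, while lactone and sulfone are inert.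

Step 10
Reactants: 15 (4aR,8aR)-7-bromo-6,6-(ethylenedioxy)-8a-(3-hydroxypropyl)-4-methyl-4-(phenylsulfonyl)-1,4,4a,5,6,8a-hexahydro-3H-isochromen-3-one
Product: 16 (4aS,8aR)-7-bromo-6,6-(ethylenedioxy)-8a-(3-hydroxypropyl)-4-methyl-1,4,4a,5,6,8a-hexahydro-3H-isochromen-3-one (both C4 epimers)
Conditions: SmI2, HMPA, THF–MeOH, −78 °C
Reagents that add atoms: none
Why: Reductive desulfonylation: divalent samarium transfers electrons to the α-sulfonyl lactone, the C–S bond breaks and the samarium enolate is protonated by methanol; with the enone masked nothing else is reducible, and the alkenyl bromide should survive at −78 °C.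

Step 11
Reactants: 16 (4aS,8aR)-7-bromo-6,6-(ethylenedioxy)-8a-(3-hydroxypropyl)-4-methyl-1,4,4a,5,6,8a-hexahydro-3H-isochromen-3-one
Product: 17 (4aS,8aR)-7-bromo-6,6-(ethylenedioxy)-8a-(3-iodopropyl)-4-methyl-1,4,4a,5,6,8a-hexahydro-3H-isochromen-3-one (both C4 epimers)
Conditions: I2, PPh3, imidazole, CH2Cl2, 0 → 25 °C
Reagents that add atoms: iodine, II
Why: Appel-type iodination of the primary alcohol through its alkoxyphosphonium salt under neutral conditions that leave the ketal, lactone and alkenyl bromide alone.

Step 12
Reactants: 17 (4aS,8aR)-7-bromo-6,6-(ethylenedioxy)-8a-(3-iodopropyl)-4-methyl-1,4,4a,5,6,8a-hexahydro-3H-isochromen-3-one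
Product: 19 tricyclic bromoalkene lactone (abietane C1–C10 trans-decalin; C4 methyl; C19(=O)–O–C20 lactone bridge between C4 and C10; C7 spiro-1,3-dioxolane; C8 bromide; C8=C9; 4S,5R,10R), via lithium enolate 18 (not isolated)
Conditions: LiN(i-Pr)2, THF, −78 → 0 °C
Reagents that add atoms: none
Why: Intramolecular enolate alkylation closes ring A (C3–C4) through a six-membered transition state; the arm on C10 can reach only one face of the lactone enolate, so C4 is set by the bridge geometry and both C4 epimers of 17 converge in 18, while the ketal prevents deprotonation at C6.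

Step 13
Reactants: 19 tricyclic bromoalkene lactone; 20 dimethyl squarate
Product: 23 4-alkenyl-2,3-dimethoxy-4-(trimethylsilyloxy)cyclobut-2-en-1-one (alkenyl = C8 of the tricyclic ketal lactone; carbinol epimers), via alkenyllithium 21 (not isolated), via lithium alkoxide 22 (not isolated)
Conditions: t-BuLi (2.1 equiv), THF, −78 °C; cannula into 20, THF, −78 °C; Me3SiCl, −78 → 0 °C
Reagents that add atoms: chlorotrimethylsilane, C[Si](C)(C)Cl
Why: Bromine–lithium exchange gives the α-ketal alkenyllithium, which adds 1,2 to one carbonyl of the squarate, and the tertiary alkoxide is silylated in the flask; the hindered lactone carbonyl next to the quaternary C4 should be spared at −78 °C, and the new carbinol centre is destroyed in step 15.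

Step 14
Reactants: 23 4-alkenyl-2,3-dimethoxy-4-(trimethylsilyloxy)cyclobut-2-en-1-one
Product: 26 4-alkenyl-3-isopropyl-2-methoxy-4-(trimethylsilyloxy)cyclobut-2-en-1-one (alkenyl = C8 of the tricyclic ketal lactone), via lithium alkoxide 24 (not isolated), via allylic trifluoroacetate 25 (not isolated)
Conditions: i-PrLi (1.2 equiv), THF, −78 °C; (CF3CO)2O, −78 °C; aq. NaHCO3
Reagents that add atoms: isopropyllithium, [Li]C(C)C; water, O
Why: 1,2-addition of the organolithium to the cyclobutenone carbonyl, then trifluoroacetylation and ionisation of the tertiary allylic alkoxide to a methoxy-stabilised cyclobutenyl cation that is hydrolysed at the far methoxy carbon; this 1,3-carbonyl transposition places isopropyl next to the silyloxy carbon and methoxy next to the new carbonyl.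

Step 15
Reactants: 26 4-alkenyl-3-isopropyl-2-methoxy-4-(trimethylsilyloxy)cyclobut-2-en-1-one
Product: 29 (4S,5R,10R)-11,14-dihydroxy-12-methoxy-7-oxoabieta-8,11,13-trien-19,20-olide, via vinylketene 27 (not isolated), via silyl ether ketal 28 (not isolated)
Conditions: degassed p-xylene, 135 °C; then 1 M HCl, THF, 25 °C, argon; Na2S2O4 wash
Reagents that add atoms: water, O
Why: Thermal cyclobutenone ring expansion: conrotatory 4π ring opening with the silyloxy group outward gives the dienylketene, 6π electrocyclisation onto C9 and tautomerisation give the arene with C11–OH free and C14–O silylated, and aqueous acid then hydrolyses the aryl ketal and the silyl ether; no stereocentre is touched.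

## Compound list

1 | methyl 2-bromopropanoate (racemic) | COC(=O)C(C)Br | starting material
2 | sodium benzenesulfinate | [Na+].[O-]S(=O)c1ccccc1 | starting material
3 | methyl 2-(phenylsulfonyl)propanoate (racemic) | COC(=O)C(C)S(=O)(=O)c1ccccc1 | intermediate
4 | 2-(phenylsulfonyl)propanoic acid (racemic) | OC(=O)C(C)S(=O)(=O)c1ccccc1 | intermediate
5 | benzoic acid | OC(=O)c1ccccc1 | starting material
6 | (3-bromopropoxy)(tert-butyl)dimethylsilane | BrCCCO[Si](C)(C)C(C)(C)C | starting material
7 | dilithium (cyclohexa-2,5-dien-1-ylidene)methanediolate | [Li]OC(O[Li])=C1C=CCC=C1 | intermediate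
8 | 1-[3-(tert-butyldimethylsilyloxy)propyl]cyclohexa-2,5-diene-1-carboxylic acid | OC(=O)C1(CCCO[Si](C)(C)C(C)(C)C)C=CCC=C1 | intermediate
9 | {1-[3-(tert-butyldimethylsilyloxy)propyl]cyclohexa-2,5-dien-1-yl}methanol | OCC1(CCCO[Si](C)(C)C(C)(C)C)C=CCC=C1 | intermediate
10 | {1-[3-(tert-butyldimethylsilyloxy)propyl]cyclohexa-2,5-dien-1-yl}methyl 2-(phenylsulfonyl)propanoate (racemic at the sulfonyl carbon) | CC(C(=O)OCC1(CCCO[Si](C)(C)C(C)(C)C)C=CCC=C1)S(=O)(=O)c1ccccc1 | intermediate
11 | {1-[3-(tert-butyldimethylsilyloxy)propyl]-4-oxocyclohexa-2,5-dien-1-yl}methyl 2-(phenylsulfonyl)propanoate (prochiral dienone, racemic at the sulfonyl carbon) | O=C1C=CC(COC(=O)C(C)S(=O)(=O)c2ccccc2)(CCCO[Si](C)(C)C(C)(C)C)C=C1 | intermediate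
12 | (4aR,8aS)-8a-[3-(tert-butyldimethylsilyloxy)propyl]-4-methyl-4-(phenylsulfonyl)-4,4a,5,8a-tetrahydro-1H-isochromene-3,6-dione (cis-fused, C4 epimers) | O=C1C=C[C@]2(CCCO[Si](C)(C)C(C)(C)C)COC(=O)C(C)(S(=O)(=O)c3ccccc3)[C@@H]2C1 | intermediate
13 | 7,8-dibromo adduct of 12 (bromine on abietane C8 and C9, epimers) | O=C1C(Br)C(Br)[C@]2(CCCO[Si](C)(C)C(C)(C)C)COC(=O)C(C)(S(=O)(=O)c3ccccc3)[C@@H]2C1 | intermediate
14 | (4aR,8aR)-7-bromo-8a-[3-(tert-butyldimethylsilyloxy)propyl]-4-methyl-4-(phenylsulfonyl)-4,4a,5,8a-tetrahydro-1H-isochromene-3,6-dione | O=C1C(Br)=C[C@]2(CCCO[Si](C)(C)C(C)(C)C)COC(=O)C(C)(S(=O)(=O)c3ccccc3)[C@@H]2C1 | intermediate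
15 | (4aR,8aR)-7-bromo-6,6-(ethylenedioxy)-8a-(3-hydroxypropyl)-4-methyl-4-(phenylsulfonyl)-1,4,4a,5,6,8a-hexahydro-3H-isochromen-3-one | BrC1=C[C@]2(CCCO)COC(=O)C(C)(S(=O)(=O)c3ccccc3)[C@@H]2CC14OCCO4 | intermediate
16 | (4aS,8aR)-7-bromo-6,6-(ethylenedioxy)-8a-(3-hydroxypropyl)-4-methyl-1,4,4a,5,6,8a-hexahydro-3H-isochromen-3-one (C4 epimers) | BrC1=C[C@]2(CCCO)COC(=O)C(C)[C@@H]2CC14OCCO4 | intermediate
17 | (4aS,8aR)-7-bromo-6,6-(ethylenedioxy)-8a-(3-iodopropyl)-4-methyl-1,4,4a,5,6,8a-hexahydro-3H-isochromen-3-one (C4 epimers) | BrC1=C[C@]2(CCCI)COC(=O)C(C)[C@@H]2CC14OCCO4 | intermediate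
18 | lithium enolate of 17 (C4=C19 enolate, C5 and C10 as in 17) | BrC1=C[C@]2(CCCI)COC(O[Li])=C(C)[C@@H]2CC14OCCO4 | intermediate
19 | tricyclic bromoalkene lactone: trans-decalin C1–C10 with C4 methyl, C19(=O)–O–C20 lactone bridge, C7 spiro-1,3-dioxolane, C8 bromide, C8=C9; 4S,5R,10R (abietane numbering) | O1CCOC12C[C@@H]3[C@@]4(C=C2Br)CCC[C@]3(C)C(=O)OC4 | intermediate
20 | dimethyl squarate (3,4-dimethoxycyclobut-3-ene-1,2-dione) | COC1=C(OC)C(=O)C1=O | starting material
21 | C8 alkenyllithium derived from 19 (C4, C5, C10 unchanged) | O1CCOC12C[C@@H]3[C@@]4(C=C2[Li])CCC[C@]3(C)C(=O)OC4 | intermediate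
22 | lithium 1-alkenyl-2,3-dimethoxy-4-oxocyclobut-2-en-1-olate (alkenyl = C8 of the tricyclic ketal lactone) | O1CCOC12C[C@@H]3[C@@]4(C=C2C5(O[Li])C(OC)=C(OC)C5=O)CCC[C@]3(C)C(=O)OC4 | intermediate
23 | 4-alkenyl-2,3-dimethoxy-4-(trimethylsilyloxy)cyclobut-2-en-1-one (alkenyl = C8 of the tricyclic ketal lactone; carbinol epimers) | O1CCOC12C[C@@H]3[C@@]4(C=C2C5(O[Si](C)(C)C)C(OC)=C(OC)C5=O)CCC[C@]3(C)C(=O)OC4 | intermediate
24 | lithium 4-alkenyl-1-isopropyl-2,3-dimethoxy-4-(trimethylsilyloxy)cyclobut-2-en-1-olate | O1CCOC12C[C@@H]3[C@@]4(C=C2C5(O[Si](C)(C)C)C(OC)=C(OC)C5(O[Li])C(C)C)CCC[C@]3(C)C(=O)OC4 | intermediate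
25 | 4-alkenyl-1-isopropyl-2,3-dimethoxy-4-(trimethylsilyloxy)cyclobut-2-en-1-yl trifluoroacetate | O1CCOC12C[C@@H]3[C@@]4(C=C2C5(O[Si](C)(C)C)C(OC)=C(OC)C5(OC(=O)C(F)(F)F)C(C)C)CCC[C@]3(C)C(=O)OC4 | intermediate
26 | 4-alkenyl-3-isopropyl-2-methoxy-4-(trimethylsilyloxy)cyclobut-2-en-1-one (alkenyl = C8 of the tricyclic ketal lactone) | O1CCOC12C[C@@H]3[C@@]4(C=C2C5(O[Si](C)(C)C)C(C(C)C)=C(OC)C5=O)CCC[C@]3(C)C(=O)OC4 | intermediate
27 | dienylketene from ring opening of 26 (C8 and the ketene arm cis on the silyloxy alkene) | O1CCOC12C[C@@H]3[C@@]4(C=C2/C(O[Si](C)(C)C)=C(C(C)C)\C(OC)=C=O)CCC[C@]3(C)C(=O)OC4 | intermediate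
28 | (4S,5R,10R)-7,7-(ethylenedioxy)-11-hydroxy-12-methoxy-14-(trimethylsilyloxy)abieta-8,11,13-trien-19,20-olide | COc1c(O)c2c(c(O[Si](C)(C)C)c1C(C)C)C4(OCCO4)C[C@@H]1[C@]23CCC[C@]1(C)C(=O)OC3 | intermediate
29 | (4S,5R,10R)-11,14-dihydroxy-12-methoxy-7-oxoabieta-8,11,13-trien-19,20-olide (CNP0159814.2) | COc1c(O)c2c(c(O)c1C(C)C)C(=O)C[C@@H]1[C@]23CCC[C@]1(C)C(=O)OC3 | target

## Step count and least certain steps

Total: 15 steps. Longest linear sequence: 13 steps (steps 3 to 15, from benzoic acid 5). Steps 1 and 2 form a two-step branch that joins at step 5.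

**Step 7 (key step).** The most likely failure is slow or reversible C–C bond formation: the nucleophilic carbon is fully substituted and the new bond joins it to a carbon flanked by the quaternary C10. A sluggish catalysed path would let an unselective background cyclisation or retro-Michael equilibration erode the enantiomeric purity. Fallback: set out from alcohol 9 and esterify it with commercial (phenylsulfonyl)acetic acid (DCC, DMAP) to {1-[3-(tert-butyldimethylsilyloxy)propyl]cyclohexa-2,5-dien-1-yl}methyl (phenylsulfonyl)acetate F1. Oxidise with the dichromate and hydroperoxide of step 6 to the dienone F2. Run the same thiourea-catalysed desymmetrisation with this secondary carbon acid, the donor class for which the catalysis is best established, to give the C4-unmethylated cis-lactone F3. In F3 the C4–H is the most acidic site, so K2CO3 and MeI in acetone methylate C4 and the route is rejoined at 12.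

**Step 6.** The oxidation may be accompanied by premature, uncatalysed cyclisation of the dienone as it forms or during chromatography, which would deliver racemic material into step 7. Fallback: set out from alcohol 9 and acetylate it (Ac2O, pyridine) to the acetate F4. Oxidise under the step 6 conditions to the dienone acetate F5. Methanolyse at 0 °C (K2CO3, MeOH) to the hydroxymethyl dienone F6. Esterify F6 with acid 4 (DCC, DMAP, −20 °C) directly before the key step, rejoining the route at 11.

**Step 13.** The lactone carbonyl may be attacked by t-BuLi or by the alkenyllithium, and silylation of the hindered tertiary alkoxide in the flask may be incomplete. Fallback: set out from 19 and carry out a bromine–magnesium exchange with n-Bu3MgLi (from n-BuMgCl and 2 n-BuLi, THF, −78 °C) to the ester-tolerant lithium dibutyl(alkenyl)magnesate F7. Add F7 to 20 and work up with aqueous NH4Cl to the tertiary alcohol F8. Silylate separately (Me3SiCl, Et3N, DMAP, CH2Cl2) to rejoin the route at 23.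

**Step 15.** The ketene may be consumed by other pathways before it closes on the hindered C9, and the free hydroquinone may oxidise in air during hydrolysis and chromatography, giving mixed redox states. Fallback: set out from 26 and run thermolysis and hydrolysis as before, then oxidise the crude product deliberately with Ag2O in ether to the chromatographically stable quinone, 12-methoxy-7,11,14-trioxoabieta-8,12-dien-19,20-olide F9. Purify F9 and reduce it with aqueous Na2S2O4 under argon directly before isolation, rejoining the route at 29.

## Further compounds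

F1 | step 7 | {1-[3-(tert-butyldimethylsilyloxy)propyl]cyclohexa-2,5-dien-1-yl}methyl (phenylsulfonyl)acetate | O=C(CS(=O)(=O)c1ccccc1)OCC1(CCCO[Si](C)(C)C(C)(C)C)C=CCC=C1
F2 | step 7 | {1-[3-(tert-butyldimethylsilyloxy)propyl]-4-oxocyclohexa-2,5-dien-1-yl}methyl (phenylsulfonyl)acetate | O=C1C=CC(COC(=O)CS(=O)(=O)c2ccccc2)(CCCO[Si](C)(C)C(C)(C)C)C=C1
F3 | step 7 | (4aR,8aS)-8a-[3-(tert-butyldimethylsilyloxy)propyl]-4-(phenylsulfonyl)-4,4a,5,8a-tetrahydro-1H-isochromene-3,6-dione (C4 epimers) | O=C1C=C[C@]2(CCCO[Si](C)(C)C(C)(C)C)COC(=O)C(S(=O)(=O)c3ccccc3)[C@@H]2C1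
F4 | step 6 | {1-[3-(tert-butyldimethylsilyloxy)propyl]cyclohexa-2,5-dien-1-yl}methyl acetate | CC(=O)OCC1(CCCO[Si](C)(C)C(C)(C)C)C=CCC=C1
F5 | step 6 | {1-[3-(tert-butyldimethylsilyloxy)propyl]-4-oxocyclohexa-2,5-dien-1-yl}methyl acetate | CC(=O)OCC1(CCCO[Si](C)(C)C(C)(C)C)C=CC(=O)C=C1
F6 | step 6 | 4-[3-(tert-butyldimethylsilyloxy)propyl]-4-(hydroxymethyl)cyclohexa-2,5-dien-1-one | OCC1(CCCO[Si](C)(C)C(C)(C)C)C=CC(=O)C=C1
F7 | step 13 | lithium dibutyl(alkenyl)magnesate derived from 19 (magnesium on C8) | O1CCOC12C[C@@H]3[C@@]4(C=C2[Mg-](CCCC)CCCC)CCC[C@]3(C)C(=O)OC4.[Li+]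
F8 | step 13 | 4-alkenyl-4-hydroxy-2,3-dimethoxycyclobut-2-en-1-one (alkenyl = C8 of the tricyclic ketal lactone) | O1CCOC12C[C@@H]3[C@@]4(C=C2C5(O)C(OC)=C(OC)C5=O)CCC[C@]3(C)C(=O)OC4
F9 | step 15 | (4S,5R,10R)-12-methoxy-7,11,14-trioxoabieta-8,12-dien-19,20-olide | COC1=C(C(C)C)C(=O)C(C(=O)C[C@@H]2[C@]34CCC[C@]2(C)C(=O)OC4)=C3C1=O
A1 | alternative 1 | 11,14-bis(4,4,5,5-tetramethyl-1,3,2-dioxaborolan-2-yl)-7-(tert-butyldimethylsilyloxy)abieta-8,11,13-trien-19,20-olide | CC(C)c1cc(B2OC(C)(C)C(C)(C)O2)c3c(c1B4OC(C)(C)C(C)(C)O4)C(O[Si](C)(C)C(C)(C)C)C[C@@H]5[C@]36CCC[C@]5(C)C(=O)OC6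
A2 | alternative 1 | lactone-bridged 1,7-diyne: ring A and 19,20-lactone with a (pinacolboryl)ethynyl group on C10 and a 2-(tert-butyldimethylsilyloxy)-4-(pinacolboryl)but-3-ynyl chain on C5 | CC(C)(C)[Si](C)(C)OC(C[C@@H]1[C@@]2(C#CB3OC(C)(C)C(C)(C)O3)CCC[C@]1(C)C(=O)OC2)C#CB1OC(C)(C)C(C)(C)O1
A3 | alternative 1 | 3-methylbut-1-yne | CC(C)C#C
A4 | alternative 2 | methyl 11,14-dihydroxy-12-methoxy-20-(methoxymethoxy)abieta-5,8,11,13-tetraen-19-oate | COc1c(O)c2c(c(O)c1C(C)C)CC=C1[C@]2(COCOC)CCC[C@]1(C)C(=O)OC
A5 | alternative 2 | methyl 2-ethenyl-3-[(methoxymethoxy)methyl]-1-methylcyclohex-2-ene-1-carboxylate (C4 configured as in the target) | C=CC1=C(COCOC)CCC[C@]1(C)C(=O)OC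
A6 | alternative 2 | 2-isopropyl-3-methoxy-1,4-benzoquinone | COC1=C(C(C)C)C(=O)C=CC1=O
A7 | alternative 3 | 12-methoxy-7-oxoabieta-8,11,13-trien-19,20-olide | COc1cc2c(cc1C(C)C)C(=O)C[C@@H]1[C@]23CCC[C@]1(C)C(=O)OC3
A8 | alternative 3 | (+)-podocarpic acid | Oc1cc2c(cc1)CC[C@@H]1[C@]2(C)CCC[C@]1(C)C(=O)O
A9 | alternative 3 | 12-methoxy-7-oxoabieta-8,11,13-trien-19-amide | COc1cc2c(cc1C(C)C)C(=O)C[C@@H]1[C@]2(C)CCC[C@]1(C)C(N)=O
A10 | alternative 3 | N-iodo-12-methoxy-7-oxoabieta-8,11,13-trien-19-amide | COc1cc2c(cc1C(C)C)C(=O)C[C@@H]1[C@]2(C)CCC[C@]1(C)C(=O)NI
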